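**Retrosynthetic overview**
- The target is cut at the CH2 bridge into a chromanol triol and a 4-hydroxy-2-pyrone. The pyrone is made separately from 3-pentanone and malonyl dichloride, and the bridge carbon comes from an iminium salt in the last step.
- The strategy rests on the dihydropyran ring of the chroman. O1, C8a, C4a and C4 are the four atoms of an ortho-quinone methide, and C3 with C2 and its two methyl groups is a trisubstituted alkene. An oxygen on C3 would polarise that alkene the wrong way, so C3 carries silicon, which becomes the hydroxyl with retention afterwards.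
- Silicon bears a trimethylsiloxy group rather than an aryl group, so that C–Si to C–OH needs only buffered peroxide. The two phenols next to the acetyl group stay methyl ethers until BBr3, which leaves exactly one free hydroxyl to become O1.
- The quinone methide precursor, a salicyl alcohol, comes from 1-(4-hydroxy-2,6-dimethoxyphenyl)ethanone by ortho-formylation and reduction. The vinylsilane comes from a Grignard reagent and a chlorodisiloxane.
- Ring order: the benzene ring is present from the start, the dihydropyran ring forms in step 4 (C3–C4 and C2–O1, C3 set), the pyrone ring forms in step 8, and the two halves are joined in step 9.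

Key step: step 4

Assumption: the sense of induction of the new cycloaddition cannot be derived from precedent, so the (R)-configured acid is written and its enantiomer would be used if a first trial gives the (S)-silane.

**Step 1**
Reactants: 1 1-(4-hydroxy-2,6-dimethoxyphenyl)ethanone
Product: 2 3-acetyl-6-hydroxy-2,4-dimethoxybenzaldehyde
Conditions: MgCl2, Et3N, (CH2O)n, MeCN, reflux; aq HCl work-up
Reagents that add atoms: paraformaldehyde (formaldehyde), C=O
Why: Magnesium-phenoxide-directed ortho-formylation (Casnati–Skattebøl reaction) places the formyl group next to the only free hydroxyl, the two ortho positions being equivalent, and stops after one formylation because the aldehyde deactivates the ring, which makes it a cleaner entry to the salicyl alcohol than base-mediated hydroxymethylation with its bis-adducts and diarylmethanes.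

**Step 2**
Reactants: 2 3-acetyl-6-hydroxy-2,4-dimethoxybenzaldehyde
Product: 3 1-[4-hydroxy-3-(hydroxymethyl)-2,6-dimethoxyphenyl]ethanone
Conditions: NaBH4 (0.5 equiv), THF/MeOH, −20 → 0 °C; pH 7 buffer
Reagents that add atoms: none
Why: Chemoselective NaBH4 reduction, in which the formyl group is reduced much faster than the acetyl group shielded by its two ortho methoxy groups, and the cold, buffered work-up keeps the acid-labile salicyl alcohol from ionising.

**Step 3**
Reactants: 4 1-bromo-2-methylprop-1-ene; 5 1-chloro-1,1,3,3,3-pentamethyldisiloxane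
Product: 7 1,1,1,3,3-pentamethyl-3-(2-methylprop-1-enyl)disiloxane, via Grignard reagent 6 (not isolated)
Conditions: Mg, THF, reflux; then 5, 0 °C → rt
Reagents that add atoms: none
Why: Grignard formation followed by nucleophilic substitution at silicon, in which chloride is displaced far faster than the siloxane oxygen, so one alkenyl group is transferred cleanly.

**Step 4**
Reactants: 3 1-[4-hydroxy-3-(hydroxymethyl)-2,6-dimethoxyphenyl]ethanone; 7 1,1,1,3,3-pentamethyl-3-(2-methylprop-1-enyl)disiloxane
Product: 9 1-[(3R)-5,7-dimethoxy-2,2-dimethyl-3-(pentamethyldisiloxanyl)-3,4-dihydro-2H-chromen-6-yl]ethanone, via quinone methide 8 (not isolated)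
Conditions: (R)-3,3'-bis(2,4,6-triisopropylphenyl)-1,1'-binaphthyl-2,2'-diyl hydrogen phosphate (10 mol %), 7 (5 equiv), 5 Å MS, toluene, −20 °C, 3 added over 6 h
Reagents that add atoms: none
Why: Proposed new method: the phosphoric acid should ionise the benzylic hydroxyl of 3 and hold the resulting quinone methide 8 as a hydrogen-bonded ion pair, whose exocyclic CH2 (the future C4) is attacked by the silicon-bearing carbon of 7, so that positive charge develops on the dimethyl-substituted carbon, which is tertiary and beta to silicon, and is quenched by the phosphate-bound phenolic oxygen (C2–O1) before the C–Si bond can turn into alignment and be lost. The closest known reactions are chiral phosphoric acid catalysed inverse-demand [4+2] cycloadditions of ortho-quinone methides with styrenes, enamides and enol ethers, and ipso attack of carbon electrophiles on vinylsilanes. The dihydropyran ring closes as the lagging C–O bond of an asynchronous hetero-Diels–Alder addition, that is, six-membered capture of a tertiary cation by oxygen inside the ion pair. C3 becomes stereogenic when C3–C4 forms, and its configuration depends on which face of the alkene meets the CH2 terminus, which only the chiral pocket of the phosphate around the bound quinone methide can differentiate (catalyst control, there being no other stereocentre). The step needs regioselectivity, secured by Markovnikov polarisation that silicon reinforces and an oxygen would reverse, the right ring oxygen, secured because only one phenol is free, and preference for the alkene over the free aromatic CH of 3 and 9, for which the alkene is used in excess and 3 is added slowly.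

**Step 5**
Reactants: 9 1-[(3R)-5,7-dimethoxy-2,2-dimethyl-3-(pentamethyldisiloxanyl)-3,4-dihydro-2H-chromen-6-yl]ethanone
Product: 10 1-[(3R)-3-hydroxy-5,7-dimethoxy-2,2-dimethyl-3,4-dihydro-2H-chromen-6-yl]ethanone
Conditions: KF, KHCO3, 30% aq H2O2, THF/MeOH, rt → 40 °C
Reagents that add atoms: hydrogen peroxide, OO
Why: Tamao–Kumada oxidation, in which hydroperoxide adds to the fluoride-activated, siloxy-bearing silicon and C3 migrates from silicon to oxygen with retention, so the (R)-silane gives the (R)-alcohol, and these buffered conditions contain no electrophile or strong acid that could attack the electron-rich ring, the aryl ketone or the beta-silyl ether (the reason for a siloxy rather than an aryl group on silicon).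

**Step 6**
Reactants: 10 1-[(3R)-3-hydroxy-5,7-dimethoxy-2,2-dimethyl-3,4-dihydro-2H-chromen-6-yl]ethanone
Product: 11 1-[(3R)-3,5,7-trihydroxy-2,2-dimethyl-3,4-dihydro-2H-chromen-6-yl]ethanone
Conditions: BBr3 (4 equiv), CH2Cl2, −78 → 0 °C; MeOH, then H2O
Reagents that add atoms: none
Why: BBr3 ether cleavage, in which both methoxy groups are ortho to the acetyl carbonyl and are cleaved at low temperature with chelation assistance (BCl3 would be expected to stop after the first), whereas the ring oxygen is a weakly basic vinylogous ester oxygen and ionisation at C2 is disfavoured by the neighbouring boron-bound C3 oxygen, so the chroman ring and C3 should remain intact.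

**Step 7**
Reactants: 12 3-pentanone
Product: 13 (Z)-trimethyl(pent-2-en-3-yloxy)silane
Conditions: TMSOTf, Et3N, CH2Cl2, 0 °C
Reagents that add atoms: trimethylsilyl trifluoromethanesulfonate, C[Si](C)(C)OS(=O)(=O)C(F)(F)F
Why: Soft enolisation and O-silylation with TMSOTf/Et3N gives the silyl enol ether (mainly Z, the geometry being lost in the next step).

**Step 8**
Reactants: 13 (Z)-trimethyl(pent-2-en-3-yloxy)silane; 14 malonyl dichloride
Product: 15 6-ethyl-4-hydroxy-5-methyl-2H-pyran-2-one
Conditions: Et2O, −78 °C → rt
Reagents that add atoms: none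
Why: Effenberger pyrone synthesis, in which the silyl enol ether is C-acylated by one acid chloride of malonyl dichloride and the resulting enol oxygen is then acylated by the other, closing the 4-hydroxy-2-pyrone ring by lactonisation.

**Step 9**
Reactants: 11 1-[(3R)-3,5,7-trihydroxy-2,2-dimethyl-3,4-dihydro-2H-chromen-6-yl]ethanone; 15 6-ethyl-4-hydroxy-5-methyl-2H-pyran-2-one
Product: 18 3-{[(3R)-6-acetyl-3,5,7-trihydroxy-2,2-dimethyl-3,4-dihydro-2H-chromen-8-yl]methyl}-6-ethyl-4-hydroxy-5-methyl-2H-pyran-2-one, via Mannich base 16 (not isolated), via quinone methide 17 (not isolated)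
Conditions: CH2=NMe2 I (1.05 equiv), MeCN, 0 °C → rt; then 15 (2 equiv), 70 °C
Reagents that add atoms: N,N-dimethylmethyleneiminium iodide, C=[N+](C)C.[I-]
Why: Mannich reaction followed by quinone methide Michael addition, in which C8, the only free position of the acylphloroglucinol ring, takes up the iminium ion, loss of dimethylamine on warming gives quinone methide 17, and the acidic pyrone adds through its C3 to restore the aromatic ring; placing the one-carbon unit fully on 11 before 15 is added should prevent symmetrical dimers, and the stereocentre is not involved.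

**Compound list**
1 | 1-(4-hydroxy-2,6-dimethoxyphenyl)ethanone | CC(=O)c1c(OC)cc(O)cc1OC | starting material
2 | 3-acetyl-6-hydroxy-2,4-dimethoxybenzaldehyde | CC(=O)c1c(OC)cc(O)c(C=O)c1OC | intermediate
3 | 1-[4-hydroxy-3-(hydroxymethyl)-2,6-dimethoxyphenyl]ethanone | CC(=O)c1c(OC)cc(O)c(CO)c1OC | intermediate
4 | 1-bromo-2-methylprop-1-ene | CC(C)=CBr | starting material
5 | 1-chloro-1,1,3,3,3-pentamethyldisiloxane | C[Si](C)(C)O[Si](C)(C)Cl | starting material
6 | (2-methylprop-1-enyl)magnesium bromide | CC(C)=C[Mg]Br | intermediate
7 | 1,1,1,3,3-pentamethyl-3-(2-methylprop-1-enyl)disiloxane | CC(C)=C[Si](C)(C)O[Si](C)(C)C | intermediate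
8 | 4-acetyl-3,5-dimethoxy-6-methylidenecyclohexa-2,4-dien-1-one | C=C1C(=O)C=C(OC)C(C(C)=O)=C1OC | intermediate
9 | 1-[(3R)-5,7-dimethoxy-2,2-dimethyl-3-(pentamethyldisiloxanyl)-3,4-dihydro-2H-chromen-6-yl]ethanone | CC(=O)c1c(OC)cc2OC(C)(C)[C@H]([Si](C)(C)O[Si](C)(C)C)Cc2c1OC | intermediate
10 | 1-[(3R)-3-hydroxy-5,7-dimethoxy-2,2-dimethyl-3,4-dihydro-2H-chromen-6-yl]ethanone | CC(=O)c1c(OC)cc2OC(C)(C)[C@H](O)Cc2c1OC | intermediate
11 | 1-[(3R)-3,5,7-trihydroxy-2,2-dimethyl-3,4-dihydro-2H-chromen-6-yl]ethanone | CC(=O)c1c(O)cc2OC(C)(C)[C@H](O)Cc2c1O | intermediate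
12 | 3-pentanone | CCC(=O)CC | starting material
13 | (Z)-trimethyl(pent-2-en-3-yloxy)silane | C/C=C(/CC)O[Si](C)(C)C | intermediate
14 | malonyl dichloride | O=C(Cl)CC(=O)Cl | starting material
15 | 6-ethyl-4-hydroxy-5-methyl-2H-pyran-2-one | CCc1oc(=O)cc(O)c1C | intermediate
16 | 1-[(3R)-8-[(dimethylamino)methyl]-3,5,7-trihydroxy-2,2-dimethyl-3,4-dihydro-2H-chromen-6-yl]ethanone | CC(=O)c1c(O)c(CN(C)C)c2OC(C)(C)[C@H](O)Cc2c1O | intermediate
17 | (3R)-6-acetyl-3,5-dihydroxy-2,2-dimethyl-8-methylidene-3,4-dihydro-2H-chromen-7(8H)-one | CC(=O)C1=C(O)C2=C(OC(C)(C)[C@H](O)C2)C(=C)C1=O | intermediate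
18 | 3-{[(3R)-6-acetyl-3,5,7-trihydroxy-2,2-dimethyl-3,4-dihydro-2H-chromen-8-yl]methyl}-6-ethyl-4-hydroxy-5-methyl-2H-pyran-2-one | CCc1oc(=O)c(Cc2c(O)c(C(C)=O)c(O)c3c2OC(C)(C)[C@H](O)C3)c(O)c1C | target

Total step count: 9. Longest linear sequence: 6 steps (steps 1, 2, 4, 5, 6, 9).

**Steps most likely to fail**

Step 4. The alkene is a weak nucleophile with no hydrogen-bonding handle, so three things may go wrong:
- the quinone methide may be consumed by Friedel–Crafts alkylation of the free aromatic position of 3 or 9, giving oligomers;
- the beta-silyl cation may shed silicon, giving a prenyl arene or a chroman without the C3 substituent;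
- facial discrimination may be poor, because the bond-forming CH2 terminus lies far from the phosphate.

The fallback uses known chemistry, sets out from 1 and returns at 10. O-Alkylation of 1 with 3-chloro-3-methylbut-1-yne (K2CO3, KI, CuI, acetone, reflux) should give the propargyl ether 1-[2,6-dimethoxy-4-(2-methylbut-3-yn-2-yloxy)phenyl]ethanone F1. Heating in N,N-diethylaniline (aryl propargyl Claisen rearrangement, 1,5-hydrogen shift, 6π electrocyclisation) should give the chromene 1-(5,7-dimethoxy-2,2-dimethyl-2H-chromen-6-yl)ethanone F2, as one regioisomer because the two ortho positions are equivalent. Jacobsen–Katsuki epoxidation with (R,R)-[N,N'-bis(3,5-di-tert-butylsalicylidene)-1,2-cyclohexanediaminato]manganese chloride (trivalent manganese), NaOCl and 4-phenylpyridine N-oxide in CH2Cl2 at 0 °C should give the epoxide 1-[(3R,4R)-3,4-epoxy-5,7-dimethoxy-2,2-dimethyl-3,4-dihydro-2H-chromen-6-yl]ethanone F3. Hydrogenolysis of the benzylic C4–O bond (H2, Pd/C, EtOAc) leaves the C3–O bond untouched and gives 10.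

Step 5. Silicon carrying fluoride or hydroperoxide may fragment with O1 as leaving group, since O1 is the oxygen of a para-acyl phenol. This would open the ring to a prenyl phenol instead of oxidising C3. The silyl group is expected to sit pseudoaxial next to the gem-dimethyl group, out of antiperiplanar alignment with C2–O1, but ring inversion could still feed the fragmentation.

The fallback sets out from 9 and returns at 10; it drives the fragmentation to completion and resets C3 by a known epoxidation. Treatment of 9 with n-Bu4NF in THF should give the prenyl phenol 1-[4-hydroxy-2,6-dimethoxy-3-(3-methylbut-2-enyl)phenyl]ethanone F4. Acetylation (Ac2O, pyridine) gives 4-acetyl-3,5-dimethoxy-2-(3-methylbut-2-enyl)phenyl acetate F5. Shi epoxidation with the D-fructose-derived ketone 1,2:4,5-di-O-isopropylidene-β-D-erythro-2,3-hexodiulo-2,6-pyranose and KHSO5 (buffered MeCN/dimethoxymethane/water, 0 °C) should give 4-acetyl-2-{[(2R)-3,3-dimethyloxiran-2-yl]methyl}-3,5-dimethoxyphenyl acetate F6; the (R) sense is the one expected from the spiro transition-state model. Methanolysis of the acetate (K2CO3, MeOH, 0 °C) gives the epoxy phenol 1-(3-{[(2R)-3,3-dimethyloxiran-2-yl]methyl}-4-hydroxy-2,6-dimethoxyphenyl)ethanone F7. Under catalytic camphorsulfonic acid in CH2Cl2 this should close 6-endo at the tertiary epoxide carbon, with the C3–O bond retained, to give 10.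

Step 9. The one-carbon unit may move between the partners by retro-Mannich exchange, giving symmetrical methylene-bridged dimers, or quinone methide 17 may condense with itself.

The fallback sets out from 11, uses 15, and returns at 18; it fixes the bridge carbon on the chroman at the aldehyde oxidation level. Ortho-formylation of 11 at C8 (MgCl2, Et3N, (CH2O)n, MeCN, reflux) should give (3R)-6-acetyl-3,5,7-trihydroxy-2,2-dimethyl-3,4-dihydro-2H-chromene-8-carbaldehyde F8. Three-component reductive alkylation of 15 with F8 and diethyl 2,6-dimethyl-1,4-dihydropyridine-3,5-dicarboxylate, catalysed by L-proline in CH2Cl2 at rt, then gives 18 by Knoevenagel condensation and conjugate hydride transfer to the alkylidene pyrandione.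

**Further compounds**
F1 | step 4 | 1-[2,6-dimethoxy-4-(2-methylbut-3-yn-2-yloxy)phenyl]ethanone | CC(=O)c1c(OC)cc(OC(C)(C)C#C)cc1OC
F2 | step 4 | 1-(5,7-dimethoxy-2,2-dimethyl-2H-chromen-6-yl)ethanone | CC(=O)c1c(OC)cc2OC(C)(C)C=Cc2c1OC
F3 | step 4 | 1-[(3R,4R)-3,4-epoxy-5,7-dimethoxy-2,2-dimethyl-3,4-dihydro-2H-chromen-6-yl]ethanone | CC(=O)c1c(OC)cc2OC(C)(C)[C@@H]3O[C@@H]3c2c1OC
F4 | step 5 | 1-[4-hydroxy-2,6-dimethoxy-3-(3-methylbut-2-enyl)phenyl]ethanone | CC(=O)c1c(OC)cc(O)c(CC=C(C)C)c1OC
F5 | step 5 | 4-acetyl-3,5-dimethoxy-2-(3-methylbut-2-enyl)phenyl acetate | CC(=O)Oc1cc(OC)c(C(C)=O)c(OC)c1CC=C(C)C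
F6 | step 5 | 4-acetyl-2-{[(2R)-3,3-dimethyloxiran-2-yl]methyl}-3,5-dimethoxyphenyl acetate | CC(=O)Oc1cc(OC)c(C(C)=O)c(OC)c1C[C@H]2OC2(C)C
F7 | step 5 | 1-(3-{[(2R)-3,3-dimethyloxiran-2-yl]methyl}-4-hydroxy-2,6-dimethoxyphenyl)ethanone | CC(=O)c1c(OC)cc(O)c(C[C@H]2OC2(C)C)c1OC
F8 | step 9 | (3R)-6-acetyl-3,5,7-trihydroxy-2,2-dimethyl-3,4-dihydro-2H-chromene-8-carbaldehyde | CC(=O)c1c(O)c(C=O)c2OC(C)(C)[C@H](O)Cc2c1O
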